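The plan cuts C1′–C2′ of the farnesyl chain together with O1–C2 of the furanone ring. Ring oxygen O1 and vinyl carbon C2′ stand 1,2 across the C2–C1′ bond, which is the retron of an alkene oxy-alkenylation. In one operation a Pd-catalysed carboalkoxylation closes O1–C2 (5-exo) in an acyclic 2-(1-silyloxyallyl)phenol and couples the resulting C1′–Pd centre with an (E)-C14 alkenyl iodide from a Negishi carboalumination. The stereoisomer mixture is then erased on purpose. Oxidation at C3 gives the racemic, enolisable coumaranone, and a stereoconvergent phosphoric acid enol catalysis with nitrosobenzene sets the C2 hydroxyl as the (R)-hemiketal.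

Key step: step 5

Assumption: the C2 hemiketal is taken to be configurationally stable in neutral or weakly acidic aprotic media (it racemises through the ring-opened 1,2-diketone once its alkoxide forms), and the phosphoric acid enantiomer that gives the 2R product is chosen by a test run.

Step 1
Reactants: 1 geranyl bromide; 2 propargyl bromide
Product: 4 (5E)-6,10-dimethylundeca-5,9-dien-1-yne, via 1,3-dilithiopropyne 3 (not isolated)
Conditions: 2, n-BuLi (2 equiv), TMEDA, Et2O–hexane, −78 °C; then 1, −78 °C → rt; H2O
Reagents that add atoms: none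
Why: Bromine–lithium exchange plus acetylide deprotonation of 2 gives dianion 3, which is alkylated by the allylic bromide only at its more nucleophilic sp3 carbon (SN2 propargylation of an alkyl halide), so the E-alkene of 1 is kept and the terminal alkyne appears on work-up.

Step 2
Reactants: 4 (5E)-6,10-dimethylundeca-5,9-dien-1-yne
Product: 6 (1E,5E)-1-iodo-2,6,10-trimethylundeca-1,5,9-triene, via (E)-alkenyldimethylalane 5 (not isolated)
Conditions: Me3Al (2 equiv), Cp2ZrCl2 (20 mol %), CH2Cl2, 0 °C → rt; then I2, THF, −30 → 0 °C
Reagents that add atoms: trimethylaluminium C[Al](C)C; iodine II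
Why: The Negishi zirconium-catalysed carboalumination adds methyl and aluminium syn across the terminal alkyne with aluminium at the terminus, iodinolysis proceeds with retention, and the isolated trisubstituted alkenes do not react, which fixes the E geometry of the future C2′=C3′ bond.

Step 3
Reactants: 7 2,4-dihydroxybenzaldehyde
Product: 8 2,4-bis(tert-butyldimethylsilyloxy)benzaldehyde
Conditions: TBSCl (2.4 equiv), imidazole (5 equiv), DMF, rt
Reagents that add atoms: tert-butyldimethylsilyl chloride CC(C)(C)[Si](C)(C)Cl
Why: Imidazole-promoted O-silylation masks both acidic phenols for the Grignard step and places on O-2 the silyl group that is relayed to the C3 oxygen in step 4.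

Step 4
Reactants: 8 2,4-bis(tert-butyldimethylsilyloxy)benzaldehyde
Product: 10 rac-5-(tert-butyldimethylsilyloxy)-2-[1-(tert-butyldimethylsilyloxy)prop-2-en-1-yl]phenol, via bromomagnesium alkoxide 9 (not isolated)
Conditions: CH2=CHMgBr (1.2 equiv), THF, −78 °C → rt; pH 7 buffer, 0 °C
Reagents that add atoms: vinylmagnesium bromide C=C[Mg]Br
Why: Grignard 1,2-addition gives alkoxide 9, in which the ortho silyl group moves from the phenol oxygen to the more basic alkoxide oxygen through a six-membered silicate (1,5-O→O silyl migration driven by phenoxide formation), which frees exactly the phenol needed and protects the C3 oxygen, while the new C3 stereocentre is racemic and is destroyed in step 6.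

Step 5
Reactants: 10 rac-5-(tert-butyldimethylsilyloxy)-2-[1-(tert-butyldimethylsilyloxy)prop-2-en-1-yl]phenol; 6 (1E,5E)-1-iodo-2,6,10-trimethylundeca-1,5,9-triene
Product: 11 3,6-bis(tert-butyldimethylsilyloxy)-2-[(2E,6E)-3,7,11-trimethyldodeca-2,6,10-trien-1-yl]-2,3-dihydrobenzofuran (racemic cis/trans mixture)
Conditions: 6 (1.2 equiv), Pd(OAc)2 (5 mol %), CPhos (12 mol %), Ag2CO3 (0.8 equiv), PhCF3, 70 °C, Ar
Reagents that add atoms: none
Why: Oxidative addition of 6 to Pd(0) and iodide abstraction by Ag2CO3 give a cationic (E)-alkenyl-Pd(II) species that binds the tethered terminal alkene of 10, the phenol oxygen attacks the internal carbon (future C2), and the primary C1′–Pd(alkenyl) intermediate reductively eliminates to forge C1′–C2′. The closest known reaction type is the Pd-catalysed alkene carboalkoxylation (oxypalladation/reductive elimination) of 2-allylphenols and γ-hydroxyalkenes with aryl and alkenyl electrophiles. The dihydrofuran ring closes in the 5-exo-trig mode (O1–C2), 6-endo attack being disfavoured for a monosubstituted alkene. The new C2 stereocentre is only biased (trans to the C3 silyloxy group) by 1,2-induction, which does not matter because C3 is oxidised in step 6 and C2 is reset in step 7. The step needs C–C reductive elimination to outrun β-hydride elimination at C2–H and Heck insertion, which the bulky electron-rich biaryl phosphine should secure, and it needs selection of one alkene out of four, which holds because the trisubstituted chain alkenes bind Pd poorly and the chain lies trans to Pd in the E-alkenyl complex, so no intramolecular insertion is possible. The E geometry set in step 2 is carried over because oxidative addition and reductive elimination are both stereoretentive.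

Step 6
Reactants: 11 3,6-bis(tert-butyldimethylsilyloxy)-2-farnesyl-2,3-dihydrobenzofuran
Product: 12 rac-6-(tert-butyldimethylsilyloxy)-2-[(2E,6E)-3,7,11-trimethyldodeca-2,6,10-trien-1-yl]benzofuran-3(2H)-one
Conditions: DDQ (1.1 equiv), CH2Cl2–pH 7 buffer (10:1), 0 °C, Ar
Reagents that add atoms: none
Why: DDQ abstracts hydride from C3–H, which is benzylic to a ring carrying O1 ortho and the silyloxy group para, and the silyloxocarbenium ion loses its silyl group to water (oxidative deprotection of an electron-rich benzylic silyl ether), while the aryl silyl ether and the isolated alkenes should stay untouched, so C3 is erased as a stereocentre and C2 becomes epimerisable.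

Step 7
Reactants: 12 rac-6-(tert-butyldimethylsilyloxy)-2-farnesylbenzofuran-3(2H)-one
Product: 14 (2R)-6-(tert-butyldimethylsilyloxy)-2-hydroxy-2-[(2E,6E)-3,7,11-trimethyldodeca-2,6,10-trien-1-yl]benzofuran-3(2H)-one, via (2S)-aminoxy ketone 13 (not isolated)
Conditions: PhNO (2.5 equiv), TRIP (10 mol %, the antipode that furnishes the (R)-hemiketal), toluene, 0 °C → rt, dark, Ar
Reagents that add atoms: nitrosobenzene O=Nc1ccccc1
Why: The chiral phosphoric acid turns both enantiomers of 12 into the same planar aromatic enol (a 3-hydroxybenzofuran) and holds it and the activated nitrosobenzene in one hydrogen-bonded assembly, so that O-selective attack by one face of C2 gives 13, whose N–O bond is cleaved by a second nitrosobenzene (asymmetric α-hydroxylation of α-branched cyclic ketones by enol catalysis, an O-nitroso aldol reaction), the catalyst thereby setting C2 as R without ever forming the hemiketal alkoxide.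

Step 8
Reactants: 14 (2R)-6-(tert-butyldimethylsilyloxy)-2-hydroxy-2-farnesylbenzofuran-3(2H)-one
Product: 15 (2R)-2,6-dihydroxy-2-[(2E,6E)-3,7,11-trimethyldodeca-2,6,10-trien-1-yl]benzofuran-3(2H)-one
Conditions: TBAF–AcOH (1:1.5, 1.2 equiv), THF, −20 → 0 °C
Reagents that add atoms: none
Why: Fluoride cleaves the phenolic silyl ether rapidly (fluoride-mediated desilylation), and the acetic acid buffer keeps the C2 hydroxyl protonated, so ring opening to the achiral 1,2-diketone, the path of racemisation, is not triggered.

Compound list
1 | geranyl bromide, (2E)-1-bromo-3,7-dimethylocta-2,6-diene | CC(C)=CCC/C(C)=C/CBr | starting material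
2 | propargyl bromide, 3-bromoprop-1-yne | C#CCBr | starting material
3 | 1,3-dilithiopropyne | [Li]CC#C[Li] | intermediate
4 | (5E)-6,10-dimethylundeca-5,9-dien-1-yne | CC(C)=CCC/C(C)=C/CCC#C | intermediate
5 | dimethyl[(1E,5E)-2,6,10-trimethylundeca-1,5,9-trien-1-yl]alane | CC(C)=CCC/C(C)=C/CC/C(C)=C/[Al](C)C | intermediate
6 | (1E,5E)-1-iodo-2,6,10-trimethylundeca-1,5,9-triene | CC(C)=CCC/C(C)=C/CC/C(C)=C/I | intermediate
7 | 2,4-dihydroxybenzaldehyde | O=Cc1ccc(O)cc1O | starting material
8 | 2,4-bis(tert-butyldimethylsilyloxy)benzaldehyde | O=Cc1ccc(O[Si](C)(C)C(C)(C)C)cc1O[Si](C)(C)C(C)(C)C | intermediate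
9 | bromomagnesium 1-[2,4-bis(tert-butyldimethylsilyloxy)phenyl]prop-2-en-1-olate (racemic) | C=CC(O[Mg]Br)c1ccc(O[Si](C)(C)C(C)(C)C)cc1O[Si](C)(C)C(C)(C)C | intermediate
10 | rac-5-(tert-butyldimethylsilyloxy)-2-[1-(tert-butyldimethylsilyloxy)prop-2-en-1-yl]phenol | C=CC(O[Si](C)(C)C(C)(C)C)c1ccc(O[Si](C)(C)C(C)(C)C)cc1O | intermediate
11 | 3,6-bis(tert-butyldimethylsilyloxy)-2-[(2E,6E)-farnesyl]-2,3-dihydrobenzofuran (racemic, C2/C3 cis/trans mixture) | CC(C)=CCC/C(C)=C/CC/C(C)=C/CC1Oc2cc(O[Si](C)(C)C(C)(C)C)ccc2C1O[Si](C)(C)C(C)(C)C | intermediate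
12 | rac-6-(tert-butyldimethylsilyloxy)-2-[(2E,6E)-farnesyl]benzofuran-3(2H)-one | CC(C)=CCC/C(C)=C/CC/C(C)=C/CC1Oc2cc(O[Si](C)(C)C(C)(C)C)ccc2C1=O | intermediate
13 | (2S)-2-(anilinooxy)-6-(tert-butyldimethylsilyloxy)-2-[(2E,6E)-farnesyl]benzofuran-3(2H)-one | CC(C)=CCC/C(C)=C/CC/C(C)=C/C[C@@]1(ONc2ccccc2)Oc2cc(O[Si](C)(C)C(C)(C)C)ccc2C1=O | intermediate
14 | (2R)-6-(tert-butyldimethylsilyloxy)-2-hydroxy-2-[(2E,6E)-farnesyl]benzofuran-3(2H)-one | CC(C)=CCC/C(C)=C/CC/C(C)=C/C[C@@]1(O)Oc2cc(O[Si](C)(C)C(C)(C)C)ccc2C1=O | intermediate
15 | (2R)-2,6-dihydroxy-2-[(2E,6E)-3,7,11-trimethyldodeca-2,6,10-trien-1-yl]benzofuran-3(2H)-one | CC(C)=CCC/C(C)=C/CC/C(C)=C/C[C@@]1(O)Oc2cc(O)ccc2C1=O | target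

Total steps: 8. Longest linear sequence: 6 (steps 3–8; the branch through steps 1, 2, 5–8 is equally long).

Steps most likely to fail

Step 5. Three processes can compete with product formation:
- The cationic alkenyl-palladium species may insert the terminal alkene (Heck pathway).
- The alkyl-palladium intermediate may undergo β-hydride elimination before the C–C bond forms.
- The phenol may expel the benzylic silyloxy group to an o-quinone methide that electrocyclises.

The fallback sets out from 10 and 6 and comes back at 11. It separates ring closure from coupling. Iodoetherification of 10 (NIS, NaHCO3, MeCN, 0 °C, 5-exo) would give 3,6-bis(tert-butyldimethylsilyloxy)-2-(iodomethyl)-2,3-dihydrobenzofuran F1. A nickel-catalysed reductive cross-electrophile coupling of F1 with 6 (NiBr2·glyme, 4,4′-di-tert-butyl-2,2′-bipyridine, Mn, DMA, rt) would then form the same C1′–C2′ bond and deliver 11.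

Step 7. Four processes can go wrong:
- An uncatalysed background reaction of the readily formed aromatic enol would give racemic product.
- Attack at nitrogen instead of oxygen of nitrosobenzene would give the hydroxyamination product.
- A nitroso-ene reaction could occur on the chain alkenes.
- Acid-catalysed ring-chain tautomerism of the product could slowly erode its enantiopurity.

The fallback sets out from 12 and comes back at 15. It replaces enol catalysis by a metal-oxo oxidation that delivers the C2 oxygen already protected. Silylation of 12 (TBSOTf, Et3N, CH2Cl2, 0 °C) would give 3,6-bis(tert-butyldimethylsilyloxy)-2-[(2E,6E)-farnesyl]benzofuran F2. An asymmetric Rubottom oxidation under Jacobsen–Katsuki conditions ((salen)Mn(III)Cl, PhIO, 4-phenylpyridine N-oxide, CH2Cl2, 0 °C) should select the electron-rich aryl-conjugated silyl enol ether over the isolated alkenes. After silyl migration it would give (2S)-2,6-bis(tert-butyldimethylsilyloxy)-2-[(2E,6E)-farnesyl]benzofuran-3(2H)-one F3. This is desilylated at both oxygens with TBAF–AcOH to 15.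

Step 6. Two processes can go wrong:
- Further dehydrogenation of the enolisable product could give the 2-alkylidene dienone.
- Loss of silanol from the cationic intermediate or from 11 could aromatise the ring to a 3-unsubstituted benzofuran.

The fallback sets out from 11 and comes back at 12. Buffered desilylation (TBAF–AcOH, THF, 0 °C) would give 2-[(2E,6E)-farnesyl]-2,3-dihydrobenzofuran-3,6-diol F4. Neutral oxidation of its benzylic alcohol with activated MnO2 (CH2Cl2, rt) would give rac-2-[(2E,6E)-farnesyl]-6-hydroxybenzofuran-3(2H)-one F5. Re-silylation (TBSCl, imidazole, DMF) then returns 12.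

Further compounds
F1 | step 5 | 3,6-bis(tert-butyldimethylsilyloxy)-2-(iodomethyl)-2,3-dihydrobenzofuran (racemic diastereomer mixture) | ICC1Oc2cc(O[Si](C)(C)C(C)(C)C)ccc2C1O[Si](C)(C)C(C)(C)C
F2 | step 7 | 3,6-bis(tert-butyldimethylsilyloxy)-2-[(2E,6E)-farnesyl]benzofuran | CC(C)=CCC/C(C)=C/CC/C(C)=C/Cc1oc2cc(O[Si](C)(C)C(C)(C)C)ccc2c1O[Si](C)(C)C(C)(C)C
F3 | step 7 | (2S)-2,6-bis(tert-butyldimethylsilyloxy)-2-[(2E,6E)-farnesyl]benzofuran-3(2H)-one | CC(C)=CCC/C(C)=C/CC/C(C)=C/C[C@@]1(O[Si](C)(C)C(C)(C)C)Oc2cc(O[Si](C)(C)C(C)(C)C)ccc2C1=O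
F4 | step 6 | 2-[(2E,6E)-farnesyl]-2,3-dihydrobenzofuran-3,6-diol (racemic diastereomer mixture) | CC(C)=CCC/C(C)=C/CC/C(C)=C/CC1Oc2cc(O)ccc2C1O
F5 | step 6 | rac-2-[(2E,6E)-farnesyl]-6-hydroxybenzofuran-3(2H)-one | CC(C)=CCC/C(C)=C/CC/C(C)=C/CC1Oc2cc(O)ccc2C1=O
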